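Retrosynthetic cuts, in order: (a) the three silicon-based O-protecting groups; (b) ring A (C1'–C6') back to its 5',6'-dihydro form; (c) C1'–C(=O), between ring A and the whole cinnamoyl unit (carbonyl, E-alkene, ring B); (d) C3'–CH2, between ring A and the C10 side chain.
Enabling feature: ring A carries oxygen on C2' and C4', 1,3 to each other around C3', and the chalcone carbonyl on C1' is beta to the C2' oxygen. The dihydro ring is therefore a cyclohexane-1,3-dione mono-enol ether (C1 = C2', C2 = C3', C3 = C4', C6 = C1'). Its C6 is the kinetic alpha-prime enolate carbon, and the array O=C–C1'–C2'–O is a 1,3-diketone that an enolate C-acylation can make.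
Forward order: dione, then enol ether, then 2-iodide. A B-alkyl Suzuki–Miyaura coupling puts the linalool chain on C2, and the C6 lithium enolate takes the complete cinnamoyl unit from an N-acylbenzotriazole. DDQ then aromatises ring A (ring B is bought), and fluoride frees the three hydroxyl groups.
Stereochemistry: the single (R)-carbinol centre is bought as (R)-(−)-linalool and no bond to it is ever broken. The E-alkene is bought in p-coumaric acid.

Key step: step 7

Assumption: commercial (R)-(−)-linalool is used in enantiopure form; the enantiomeric purity of 16 should equal that of the linalool used, because no step acts at the carbinol carbon.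

Step 1
Reactants: 1 cyclohexane-1,3-dione
Product: 2 3-[2-(trimethylsilyl)ethoxy]cyclohex-2-en-1-one
Conditions: Me3SiCH2CH2OH (1.2 equiv), TsOH·H2O (2 mol %), benzene, reflux, Dean–Stark
Reagents that add atoms: 2-(trimethylsilyl)ethanol, C[Si](C)(C)CCO
Why: Acid-catalysed enol etherification of a cyclic 1,3-dione (vinylogous Fischer esterification) is driven by azeotropic removal of water; the symmetric dione can give only one enol ether, and the primary beta-silyl alcohol tolerates catalytic TsOH.

Step 2
Reactants: 2 3-[2-(trimethylsilyl)ethoxy]cyclohex-2-en-1-one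
Product: 3 2-iodo-3-[2-(trimethylsilyl)ethoxy]cyclohex-2-en-1-one
Conditions: NIS (1.05 equiv), MeCN, 0 °C to rt, dark
Reagents that add atoms: N-iodosuccinimide, O=C1CCC(=O)N1I
Why: Electrophilic alpha-iodination of a vinylogous ester: C2 is the nucleophilic carbon of the push–pull alkene and the only site that should react with NIS.

Step 3
Reactants: 4 (R)-(−)-linalool
Product: 5 (3R)-3,7-dimethyl-3-(triethylsilyloxy)octa-1,6-diene
Conditions: TESOTf (1.2 equiv), 2,6-lutidine (2 equiv), CH2Cl2, −78 to 0 °C
Reagents that add atoms: triethylsilyl triflate, CC[Si](CC)(CC)OS(=O)(=O)C(F)(F)F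
Why: O-silylation of a hindered tertiary alcohol with a silyl triflate and a hindered base forms only the O–Si bond, so the (R) configuration is kept, and the buffered cold medium suppresses ionisation of the tertiary allylic alcohol.

Step 4
Reactants: 5 (3R)-3,7-dimethyl-3-(triethylsilyloxy)octa-1,6-diene; 3 2-iodo-3-[2-(trimethylsilyl)ethoxy]cyclohex-2-en-1-one
Product: 7 2-[(3R)-3,7-dimethyl-3-(triethylsilyloxy)oct-6-en-1-yl]-3-[2-(trimethylsilyl)ethoxy]cyclohex-2-en-1-one, via B-alkyl-9-BBN borane 6 (not isolated)
Conditions: 9-BBN-H (0.5 M in THF, 1.2 equiv), 0 °C to rt; then 3, PdCl2(dppf)·CH2Cl2 (5 mol %), AsPh3 (5 mol %), Cs2CO3 (2 equiv), degassed DMF/THF/H2O, rt to 45 °C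
Reagents that add atoms: 9-borabicyclo[3.3.1]nonane (9-BBN-H), B1C2CCCC1CCC2 (boron and its bicycle stay in 6 only; 7 keeps one hydrogen)
Why: 9-BBN-H hydroborates the monosubstituted vinyl group anti-Markovnikov much faster than the trisubstituted alkene, and the primary borane then enters a B-alkyl Suzuki–Miyaura coupling with the alpha-iodoenone (oxidative addition of zerovalent palladium into the carbon–iodine bond), which places the chain on C2 between the two oxygenated carbons without touching the stereocentre.

Step 5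
Reactants: 8 (E)-4-hydroxycinnamic acid (p-coumaric acid)
Product: 10 (E)-4-(tert-butyldimethylsilyloxy)cinnamic acid, via bis-silylated ester 9 (not isolated)
Conditions: TBSCl (2.3 equiv), imidazole (5 equiv), DMF, rt; then AcOH/THF/H2O, rt
Reagents that add atoms: tert-butyldimethylsilyl chloride, CC(C)(C)[Si](C)(C)Cl
Why: Exhaustive silylation followed by selective hydrolysis works because the silyl ester is far more labile to aqueous acetic acid than the aryl silyl ether, and the E-alkene is not involved.

Step 6
Reactants: 10 (E)-4-(tert-butyldimethylsilyloxy)cinnamic acid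
Product: 11 (E)-1-(1H-benzotriazol-1-yl)-3-[4-(tert-butyldimethylsilyloxy)phenyl]prop-2-en-1-one
Conditions: 1H-benzotriazole (1.1 equiv), DCC (1.1 equiv), CH2Cl2, 0 °C to rt
Reagents that add atoms: 1H-benzotriazole, c1ccc2[nH]nnc2c1
Why: Carbodiimide-mediated N-acylation of benzotriazole under neutral conditions should give a storable activated amide that acts as an acid chloride equivalent and leaves the aryl silyl ether alone.

Step 7
Reactants: 7 2-[(3R)-3,7-dimethyl-3-(triethylsilyloxy)oct-6-en-1-yl]-3-[2-(trimethylsilyl)ethoxy]cyclohex-2-en-1-one; 11 (E)-1-(1H-benzotriazol-1-yl)-3-[4-(tert-butyldimethylsilyloxy)phenyl]prop-2-en-1-one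
Product: 14 6-{(E)-3-[4-(tert-butyldimethylsilyloxy)phenyl]prop-2-enoyl}-2-[(3R)-3,7-dimethyl-3-(triethylsilyloxy)oct-6-en-1-yl]-3-[2-(trimethylsilyl)ethoxy]cyclohex-2-en-1-one (drawn as its chelated C1 enol), via lithium dienolate 12 (not isolated), via lithium diketonate 13 (not isolated)
Conditions: LDA (1.1 equiv), THF, −78 °C, 45 min; LiHMDS (1.1 equiv); 11 (1.3 equiv) in THF added quickly, −78 to −40 °C; AcOH quench at −78 °C
Reagents that add atoms: LDA, CC(C)N([Li])C(C)C (lithium of 12 only); LiHMDS, C[Si](C)(C)N([Li])[Si](C)(C)C (lithium of 13 only)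
Why: LDA removes the kinetically most accessible proton of vinylogous ester 7, the one on C6 (alpha-prime to C1=O, the future C1' of ring A), to give the cross-conjugated lithium dienolate 12, which adds to the activated carbonyl of 11 and expels benzotriazolide (addition–elimination, a crossed Claisen-type C-acylation). The closest known reaction types are the alpha-prime functionalisation of 3-alkoxyenones used in Stork–Danheiser sequences and the C-acylation of ketone lithium enolates with N-acylbenzotriazoles or acyl cyanides. No ring is closed, and the only new stereocentre (C6) is a freely enolising 1,3-dicarbonyl carbon that is erased in step 8 and needs no control, while the remote (R)-carbinol centre is untouched. Site selectivity comes from the C3 alkoxy group, which leaves C4–H removal as the slower thermodynamic path, and from the side chain on C2, which blocks the other nucleophilic carbon. C- over O-acylation should follow from lithium chelation between the enolate oxygen and the acylbenzotriazole, and 1,2- over 1,4-attack from the low temperature, the very electrophilic amide carbonyl and the para-silyloxy donor that deactivates the beta-carbon. Compound 11 has no alpha-hydrogen and so cannot be enolised or give a ketene, and the hindered LiHMDS takes the acidic proton of the product (as chelate 13) so that 12 is not quenched by it.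

Step 8
Reactants: 14 6-cinnamoyl vinylogous ester (chelated enol)
Product: 15 (E)-3-[4-(tert-butyldimethylsilyloxy)phenyl]-1-{3-[(3R)-3,7-dimethyl-3-(triethylsilyloxy)oct-6-en-1-yl]-2-hydroxy-4-[2-(trimethylsilyl)ethoxy]phenyl}prop-2-en-1-one
Conditions: DDQ (1.1 equiv), 1,4-dioxane, rt
Reagents that add atoms: none
Why: Dehydrogenative aromatisation: DDQ abstracts hydride from C5 of the dienol (the cation is stabilised by the enol oxygen) and loss of the C4 proton gives the arene, driven by aromaticity and the chelated ortho-hydroxyaryl ketone, while the isolated trisubstituted alkene and the silyl ethers should be inert to one equivalent at rt.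

Step 9
Reactants: 15 protected chalcone
Product: 16 (E)-1-{2,4-dihydroxy-3-[(3R)-3-hydroxy-3,7-dimethyloct-6-en-1-yl]phenyl}-3-(4-hydroxyphenyl)prop-2-en-1-one
Conditions: TBAF (1.0 M in THF, 6 equiv), THF, 0 to 45 °C; AcOH quench
Reagents that add atoms: none
Why: In this global fluoride deprotection the aryl TBS and tertiary TES ethers fall by attack at silicon and the 2-(trimethylsilyl)ethyl ether by fluoride-induced beta-elimination (ethene and Me3SiF), for which the para-acylphenoxide is a good leaving group; no acid is present that could ionise the tertiary alcohol or the alkene, basic medium keeps a 2'-hydroxychalcone in its open form, and the C–O bond at the stereocentre is not broken.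

Compound list
1 | cyclohexane-1,3-dione | O=C1CCCC(=O)C1 | starting material
2 | 3-[2-(trimethylsilyl)ethoxy]cyclohex-2-en-1-one | O=C1C=C(OCC[Si](C)(C)C)CCC1 | intermediate
3 | 2-iodo-3-[2-(trimethylsilyl)ethoxy]cyclohex-2-en-1-one | O=C1C(I)=C(OCC[Si](C)(C)C)CCC1 | intermediate
4 | (R)-(−)-linalool, (3R)-3,7-dimethylocta-1,6-dien-3-ol | CC(C)=CCC[C@@](C)(O)C=C | starting material
5 | (3R)-3,7-dimethyl-3-(triethylsilyloxy)octa-1,6-diene | CC(C)=CCC[C@@](C)(O[Si](CC)(CC)CC)C=C | intermediate
6 | 9-[(3S)-3,7-dimethyl-3-(triethylsilyloxy)oct-6-en-1-yl]-9-borabicyclo[3.3.1]nonane (same spatial arrangement; the descriptor changes only through CIP ranking of the boron-bearing arm) | CC(C)=CCC[C@@](C)(O[Si](CC)(CC)CC)CCB1C2CCCC1CCC2 | intermediate (not isolated)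
7 | 2-[(3R)-3,7-dimethyl-3-(triethylsilyloxy)oct-6-en-1-yl]-3-[2-(trimethylsilyl)ethoxy]cyclohex-2-en-1-one | CC(C)=CCC[C@@](C)(O[Si](CC)(CC)CC)CCC1=C(OCC[Si](C)(C)C)CCCC1=O | intermediate
8 | (E)-4-hydroxycinnamic acid (p-coumaric acid) | O=C(O)/C=C/c1ccc(O)cc1 | starting material
9 | tert-butyldimethylsilyl (E)-4-(tert-butyldimethylsilyloxy)cinnamate | CC(C)(C)[Si](C)(C)OC(=O)/C=C/c1ccc(O[Si](C)(C)C(C)(C)C)cc1 | intermediate (not isolated)
10 | (E)-4-(tert-butyldimethylsilyloxy)cinnamic acid | O=C(O)/C=C/c1ccc(O[Si](C)(C)C(C)(C)C)cc1 | intermediate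
11 | (E)-1-(1H-benzotriazol-1-yl)-3-[4-(tert-butyldimethylsilyloxy)phenyl]prop-2-en-1-one | O=C(/C=C/c1ccc(O[Si](C)(C)C(C)(C)C)cc1)n1nnc2ccccc21 | intermediate
12 | lithium C1,C6-dienolate of 7 (cross-conjugated, R side chain) | CC(C)=CCC[C@@](C)(O[Si](CC)(CC)CC)CCC1=C(OCC[Si](C)(C)C)CCC=C1O[Li] | intermediate (not isolated)
13 | lithium diketonate of 14 | CC(C)=CCC[C@@](C)(O[Si](CC)(CC)CC)CCC1=C(OCC[Si](C)(C)C)CCC(C(=O)/C=C/c2ccc(O[Si](C)(C)C(C)(C)C)cc2)=C1O[Li] | intermediate (not isolated)
14 | 6-{(E)-3-[4-(tert-butyldimethylsilyloxy)phenyl]prop-2-enoyl}-2-[(3R)-3,7-dimethyl-3-(triethylsilyloxy)oct-6-en-1-yl]-3-[2-(trimethylsilyl)ethoxy]cyclohex-2-en-1-one, chelated C1 enol | CC(C)=CCC[C@@](C)(O[Si](CC)(CC)CC)CCC1=C(OCC[Si](C)(C)C)CCC(C(=O)/C=C/c2ccc(O[Si](C)(C)C(C)(C)C)cc2)=C1O | intermediate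
15 | (E)-3-[4-(tert-butyldimethylsilyloxy)phenyl]-1-{3-[(3R)-3,7-dimethyl-3-(triethylsilyloxy)oct-6-en-1-yl]-2-hydroxy-4-[2-(trimethylsilyl)ethoxy]phenyl}prop-2-en-1-one | CC(C)=CCC[C@@](C)(O[Si](CC)(CC)CC)CCc1c(OCC[Si](C)(C)C)ccc(C(=O)/C=C/c2ccc(O[Si](C)(C)C(C)(C)C)cc2)c1O | intermediate
16 | (E)-1-{2,4-dihydroxy-3-[(3R)-3-hydroxy-3,7-dimethyloct-6-en-1-yl]phenyl}-3-(4-hydroxyphenyl)prop-2-en-1-one | CC(C)=CCC[C@@](C)(O)CCc1c(O)ccc(C(=O)/C=C/c2ccc(O)cc2)c1O | target

Total steps: 9. Longest linear sequence: 6 steps (1, 2, 4, 7, 8, 9).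

Steps most likely to fail

1. Step 7. The acylation may be eroded by O-acylation of the dienolate, by conjugate addition to the cinnamoyl beta-carbon, or by proton transfer from the acidic product to unreacted enolate. The fallback lowers the oxidation level of the electrophile. It sets out from 7 and comes back at 14. Commercial (E)-4-hydroxycinnamaldehyde is silylated (TBSCl, imidazole, DMF) to (E)-3-[4-(tert-butyldimethylsilyloxy)phenyl]prop-2-enal F1. The dienolate made from 7 with LDA at −78 °C adds 1,2 to F1 in an aldol reaction. This forms the same C6–C bond, and its aldolate product is not acidic. It gives the 6-(1-hydroxy-3-arylallyl) vinylogous ester F2 as a mixture at the two new centres, both of which are erased later. Buffered Dess–Martin oxidation (NaHCO3, CH2Cl2) of the carbinol then gives 14.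

2. Step 8. Hydride abstraction may be slow. It may also be followed by over-oxidation at the new benzylic CH2 next to the free phenol or at the allylic positions of the side chain. The fallback replaces hydride abstraction by selenoxide elimination. It sets out from 14 and comes back at 15. The 1,3-dicarbonyl carbon C6 is selenenylated with PhSeCl and pyridine (CH2Cl2, 0 °C) to the 6-(phenylselanyl) diketone F3. Oxidation with one equivalent of mCPBA at −78 °C, where selenium reacts far faster than the alkene, gives the selenoxide F4. On warming, F4 undergoes syn-elimination toward C5–H, and tautomerisation gives 15.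

3. Step 9. Fragmentation of the silylethyl ether may stall once the substrate has become a polyphenoxide. Long exposure to warm basic fluoride may then cause retro-aldol cleavage or cyclisation of the chalcone. The fallback changes the protecting-group plan so that the last step cleaves only plain silyl ethers. It sets out from 7 and comes back at 16. Compound 7 is hydrolysed (LiOH, THF/H2O, 50 °C; NaH2PO4 work-up) to 2-[(3R)-3,7-dimethyl-3-(triethylsilyloxy)oct-6-en-1-yl]cyclohexane-1,3-dione F5. This is O-silylated (TIPSOTf, Et3N, CH2Cl2, −78 °C) to the 3-(triisopropylsilyloxy)enone F6. F6 is acylated at C6 with 11 under the conditions of step 7 to the chelated enol F7, and F7 is aromatised with DDQ as in step 8 to the 4'-O-triisopropylsilyl chalcone F8. AcOH-buffered TBAF (THF, 0 °C) should then remove all three silyl ethers and give 16. Any silyl migration between the ring oxygens on the way is harmless, because every O-silyl group is removed at the end.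

Further compounds
F1 | step 7 | (E)-3-[4-(tert-butyldimethylsilyloxy)phenyl]prop-2-enal | O=C/C=C/c1ccc(O[Si](C)(C)C(C)(C)C)cc1
F2 | step 7 | 6-{(E)-1-hydroxy-3-[4-(tert-butyldimethylsilyloxy)phenyl]prop-2-en-1-yl}-2-[(3R)-3,7-dimethyl-3-(triethylsilyloxy)oct-6-en-1-yl]-3-[2-(trimethylsilyl)ethoxy]cyclohex-2-en-1-one (mixture at C6 and the carbinol carbon) | CC(C)=CCC[C@@](C)(O[Si](CC)(CC)CC)CCC1=C(OCC[Si](C)(C)C)CCC(C(O)/C=C/c2ccc(O[Si](C)(C)C(C)(C)C)cc2)C1=O
F3 | step 8 | 6-(phenylselanyl) derivative of the keto form of 14 (mixture at C6) | CC(C)=CCC[C@@](C)(O[Si](CC)(CC)CC)CCC1=C(OCC[Si](C)(C)C)CCC([Se]c2ccccc2)(C(=O)/C=C/c2ccc(O[Si](C)(C)C(C)(C)C)cc2)C1=O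
F4 | step 8 | selenoxide of F3 | CC(C)=CCC[C@@](C)(O[Si](CC)(CC)CC)CCC1=C(OCC[Si](C)(C)C)CCC([Se](=O)c2ccccc2)(C(=O)/C=C/c2ccc(O[Si](C)(C)C(C)(C)C)cc2)C1=O
F5 | step 9 | 2-[(3R)-3,7-dimethyl-3-(triethylsilyloxy)oct-6-en-1-yl]cyclohexane-1,3-dione | CC(C)=CCC[C@@](C)(O[Si](CC)(CC)CC)CCC1C(=O)CCCC1=O
F6 | step 9 | 2-[(3R)-3,7-dimethyl-3-(triethylsilyloxy)oct-6-en-1-yl]-3-(triisopropylsilyloxy)cyclohex-2-en-1-one | CC(C)=CCC[C@@](C)(O[Si](CC)(CC)CC)CCC1=C(O[Si](C(C)C)(C(C)C)C(C)C)CCCC1=O
F7 | step 9 | 6-{(E)-3-[4-(tert-butyldimethylsilyloxy)phenyl]prop-2-enoyl} derivative of F6, chelated C1 enol | CC(C)=CCC[C@@](C)(O[Si](CC)(CC)CC)CCC1=C(O[Si](C(C)C)(C(C)C)C(C)C)CCC(C(=O)/C=C/c2ccc(O[Si](C)(C)C(C)(C)C)cc2)=C1O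
F8 | step 9 | (E)-3-[4-(tert-butyldimethylsilyloxy)phenyl]-1-{3-[(3R)-3,7-dimethyl-3-(triethylsilyloxy)oct-6-en-1-yl]-2-hydroxy-4-(triisopropylsilyloxy)phenyl}prop-2-en-1-one | CC(C)=CCC[C@@](C)(O[Si](CC)(CC)CC)CCc1c(O[Si](C(C)C)(C(C)C)C(C)C)ccc(C(=O)/C=C/c2ccc(O[Si](C)(C)C(C)(C)C)cc2)c1O
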